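**Strategy.** The flavonol is cut at C4, the ring C carbonyl. This single carbon sits between C4a of ring A and the oxygen-bearing C3, so it is supplied as carbon monoxide. A palladium-catalysed carbonylative α-arylation joins three components: a ring A aryl iodide (iodine at the future C4a, between two equivalent MOM ethers that become O1 and the C5 hydroxyl, with the C7 methoxy and both prenyl groups in place), CO, and the sodium enolate of a ring B α-(methoxymethoxy) ketone. It forms C4a–C4 and C3–C4 at once. Because ring A of the precursor is mirror-symmetric, either phenol closes ring C to the same flavonol on acidic MOM removal.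

Key step: step 10

**Remarks on the chemistry**
- Abbreviations: prenyl = 3-methylbut-2-en-1-yl; MOM = methoxymethyl.
- Ring A: C4a is not the only ring A carbon lying between two oxygen-bearing carbons. C6 (between C5 and C7) and C8 (between C7 and C8a) do so as well. C4a is singled out because it lies between C5 and C8a, and because in arene 12 it is the only ring carbon that still bears hydrogen, so metalation can only occur there.
- Stereochemistry: C2 of diketone 22 is a stereogenic centre. The key step therefore creates one stereocentre, racemic and uncontrolled (and largely enolised). It becomes the sp2 carbon C3 in step 11; the target is achiral.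
- Route to the iodide: the prenyl groups are built by Claisen rearrangement of allyl ethers followed by cross-metathesis. Direct C-alkylation of the phenol with prenyl bromide would divide between O-, mono-C-, di-C- and geminal alkylation. The ester of 1 blocks the future C4a until it is needed.
- Key step: the ketone is used in twofold amount with one equivalent of base per ketone. The second enolate, not free amide, then takes up the acidic proton of 22.
- Stoichiometry: where a step builds two molecules of a numbered reactant into the product (steps 2 and 4), the second equivalent is also entered under "Reagents that add atoms".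

**Route**

Step 1
Reactants: 1 methyl 2,4,6-trihydroxybenzoate
Product: 2 methyl 2,6-dihydroxy-4-methoxybenzoate
Conditions: Me2SO4 (1.05 equiv), K2CO3 (1.1 equiv), acetone, rt
Reagents that add atoms: dimethyl sulfate, COS(=O)(=O)OC
Why: Williamson O-methylation should stop at the monoether because the C4 hydroxyl, para to the ester and not hydrogen-bonded, is the most acidic and most exposed phenol, while the C2 and C6 hydroxyls are held by the ester carbonyl.

Step 2
Reactants: 2 methyl 2,6-dihydroxy-4-methoxybenzoate; 3 allyl bromide
Product: 4 methyl 2,6-bis(allyloxy)-4-methoxybenzoate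
Conditions: allyl bromide (2.5 equiv), K2CO3 (3 equiv), DMF, 60 °C
Reagents that add atoms: allyl bromide (second equivalent), C=CCBr
Why: Twofold Williamson etherification with carbonate in a dipolar aprotic solvent favours O- over C-allylation and, with excess bromide and warming, alkylates both hydrogen-bonded phenols, each taking one molecule of allyl bromide.

Step 3
Reactants: 4 methyl 2,6-bis(allyloxy)-4-methoxybenzoate
Product: 6 methyl 3,5-diallyl-2,6-dihydroxy-4-methoxybenzoate, via mono-rearranged phenol 5 (not isolated)
Conditions: N,N-diethylaniline, 195 °C, sealed tube, Ar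
Reagents that add atoms: none
Why: Double aromatic Claisen rearrangement ([3,3]-sigmatropic shift, then tautomerisation) can only deliver the allyl groups to C3 and C5 because C1 is blocked by the ester, and the basic solvent suppresses acid-catalysed cyclisation of the new ortho-allylphenols.

Step 4
Reactants: 6 methyl 3,5-diallyl-2,6-dihydroxy-4-methoxybenzoate; 7 2-methylbut-2-ene
Product: 9 methyl 2,6-dihydroxy-4-methoxy-3,5-diprenylbenzoate, via monoprenyl ester 8 (not isolated)
Conditions: second-generation Grubbs catalyst RuCl2(=CHPh)(PCy3)(H2IMes) (5 mol%), 2-methylbut-2-ene/CH2Cl2, 40 °C, sealed tube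
Reagents that add atoms: 2-methylbut-2-ene (second equivalent), CC=C(C)C
Why: Olefin cross-metathesis of each terminal allyl group with excess 2-methylbut-2-ene should give the prenyl group with loss of propene; the new olefin carries two identical methyl groups, so no geometry has to be controlled, and the phenols are tied up by hydrogen bonds to the ester.

Step 5
Reactants: 9 methyl 2,6-dihydroxy-4-methoxy-3,5-diprenylbenzoate
Product: 11 5-methoxy-4,6-diprenylbenzene-1,3-diol, via carboxylic acid 10 (not isolated)
Conditions: KOH (aq), MeOH, 80 °C, Ar; then NaH2PO4 (aq) to pH 6, 50 °C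
Reagents that add atoms: none
Why: Saponification is followed by protodecarboxylation, which is easy here because ipso protonation of the carboxyl-bearing carbon is assisted by three ortho/para oxygen donors, and the basic to near-neutral medium gives the ortho-prenylphenols no chance to cyclise to chromans.

Step 6
Reactants: 11 5-methoxy-4,6-diprenylbenzene-1,3-diol
Product: 12 5-methoxy-1,3-bis(methoxymethoxy)-4,6-diprenylbenzene
Conditions: NaH (2.5 equiv), MOMCl (2.5 equiv), DMF, 0 °C to rt
Reagents that add atoms: chloromethyl methyl ether, COCCl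
Why: O-alkylation of the bis-phenoxide with the hard electrophile MOMCl (Williamson-type acetal formation) protects both phenols and installs the two directing groups for the next step.

Step 7
Reactants: 12 5-methoxy-1,3-bis(methoxymethoxy)-4,6-diprenylbenzene
Product: 14 2-iodo-5-methoxy-1,3-bis(methoxymethoxy)-4,6-diprenylbenzene, via aryllithium 13 (not isolated)
Conditions: n-BuLi (1.2 equiv), THF, 0 °C; then I2 (1.3 equiv), THF, −78 °C to rt
Reagents that add atoms: iodine, [I][I]
Why: Directed ortho-metalation should take the only ring hydrogen, which lies between two MOM ethers that pre-coordinate the base and so outpaces removal of a benzylic-allylic prenyl hydrogen, and the aryllithium is trapped by iodine at low temperature without touching the olefins.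

Step 8
Reactants: 15 1-(3-hydroxy-4-methoxyphenyl)ethanone
Product: 18 2-hydroxy-1-(3-hydroxy-4-methoxyphenyl)ethanone, via bis-silyl enol ether 16 (not isolated), via silyloxy ketone 17 (not isolated)
Conditions: LiN(SiMe3)2 (2.3 equiv), Me3SiCl (2.6 equiv), THF, −78 to 0 °C; then mCPBA (1.1 equiv), NaHCO3, CH2Cl2, 0 °C; then citric acid, MeOH, rt
Reagents that add atoms: 3-chloroperoxybenzoic acid (mCPBA), OOC(=O)c1cccc(Cl)c1
Why: Rubottom oxidation: double silylation masks the phenol and gives the silyl enol ether, the peracid epoxidises this most electron-rich olefin and silyl migration gives the α-silyloxy ketone, after which mild methanolysis frees both hydroxyls.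

Step 9
Reactants: 18 2-hydroxy-1-(3-hydroxy-4-methoxyphenyl)ethanone
Product: 19 2-(methoxymethoxy)-1-[4-methoxy-3-(methoxymethoxy)phenyl]ethanone
Conditions: MOMCl (3 equiv), i-Pr2NEt (4 equiv), CH2Cl2, 0 °C to rt
Reagents that add atoms: chloromethyl methyl ether, COCCl
Why: O-alkylation with MOMCl and a hindered amine base (acetal protection) caps the phenol and the primary ketol hydroxyl in one operation without enolising the ketone.

Step 10
Reactants: 14 2-iodo-5-methoxy-1,3-bis(methoxymethoxy)-4,6-diprenylbenzene; 20 carbon monoxide; 19 2-(methoxymethoxy)-1-[4-methoxy-3-(methoxymethoxy)phenyl]ethanone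
Product: 22 2-(methoxymethoxy)-1-[4-methoxy-3-(methoxymethoxy)phenyl]-3-[4-methoxy-2,6-bis(methoxymethoxy)-3,5-diprenylphenyl]propane-1,3-dione (racemic at C2), via sodium enolate 21 (not isolated)
Conditions: 19 (2 equiv), NaN(SiMe3)2 (2 equiv), THF, 0 °C; then 14, Pd(dba)2 (5 mol%), Ph2P(CH2)3PPh2 (5 mol%), CO (1 atm), THF, 80 °C; NH4Cl (aq)
Reagents that add atoms: none
Why: Zerovalent palladium bearing the chelating diphosphine inserts into the C–I bond of 14, CO then inserts to give an aroyl complex of divalent palladium, enolate 21 takes the place of iodide and C–C reductive elimination forms C3–C4, after which the acidic C2–H of 22 is removed by the second equivalent of enolate, which makes the sequence irreversible. The closest known reaction type is the palladium-catalysed carbonylative α-arylation of aryl ketones with aryl iodides to 1,3-diketones under these conditions; an α-alkoxy ketone and a 2,6-dialkoxy aryl iodide lie at the edge of that scope, which is why the risk of the route is placed here. No ring closes, and the single new stereocentre, C2 of 22, arises racemic and uncontrolled and is erased in step 11. The step needs carbonylative C-acylation to win over direct α-arylation, O-acylation and amide formation: the two ortho MOM ethers crowd the aryl–palladium bond so that CO insertion, which moves the metal one atom out of the pocket, precedes attack of the enolate, the bite angle of the diphosphine favours the C-bound enolate and its reductive elimination, and no free amide base is present. Both positions ortho to iodine are substituted, so neither aryne formation nor ortho-metalation can divert 14 under the basic conditions.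

Step 11
Reactants: 22 2-(methoxymethoxy)-1-[4-methoxy-3-(methoxymethoxy)phenyl]-3-[4-methoxy-2,6-bis(methoxymethoxy)-3,5-diprenylphenyl]propane-1,3-dione
Product: 25 3,5-dihydroxy-2-(3-hydroxy-4-methoxyphenyl)-7-methoxy-6,8-diprenyl-4H-chromen-4-one (CNP0261856.0), via triphenol diketone 23 (not isolated), via 3-O-MOM flavone 24 (not isolated)
Conditions: HCl (3 M aq, excess), MeOH–THF, 45 °C
Reagents that add atoms: none
Why: Acid-catalysed acetal methanolysis frees the phenols, one of the two equivalent ring A phenols adds to the ring B carbonyl and loses water (cyclodehydration of a 2-hydroxyaryl 1,3-diketone to the 4-pyranone), and the remaining MOM group, now on the C3 enol oxygen, falls under the same conditions, while the mild temperature and the hydrogen bond from the C5 hydroxyl to the C4 carbonyl hold back addition of phenols to the prenyl olefins.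

**Compound list**

1 | methyl 2,4,6-trihydroxybenzoate | COC(=O)c1c(O)cc(O)cc1O | starting material
2 | methyl 2,6-dihydroxy-4-methoxybenzoate | COC(=O)c1c(O)cc(OC)cc1O | intermediate
3 | allyl bromide (3-bromoprop-1-ene) | C=CCBr | starting material
4 | methyl 2,6-bis(allyloxy)-4-methoxybenzoate | COC(=O)c1c(OCC=C)cc(OC)cc1OCC=C | intermediate
5 | methyl 3-allyl-6-(allyloxy)-2-hydroxy-4-methoxybenzoate (not isolated) | COC(=O)c1c(O)c(CC=C)c(OC)cc1OCC=C | intermediate
6 | methyl 3,5-diallyl-2,6-dihydroxy-4-methoxybenzoate | COC(=O)c1c(O)c(CC=C)c(OC)c(CC=C)c1O | intermediate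
7 | 2-methylbut-2-ene | CC=C(C)C | starting material
8 | methyl 3-allyl-2,6-dihydroxy-4-methoxy-5-prenylbenzoate (not isolated) | COC(=O)c1c(O)c(CC=C)c(OC)c(CC=C(C)C)c1O | intermediate
9 | methyl 2,6-dihydroxy-4-methoxy-3,5-diprenylbenzoate | COC(=O)c1c(O)c(CC=C(C)C)c(OC)c(CC=C(C)C)c1O | intermediate
10 | 2,6-dihydroxy-4-methoxy-3,5-diprenylbenzoic acid (not isolated) | OC(=O)c1c(O)c(CC=C(C)C)c(OC)c(CC=C(C)C)c1O | intermediate
11 | 5-methoxy-4,6-diprenylbenzene-1,3-diol | COc1c(CC=C(C)C)c(O)cc(O)c1CC=C(C)C | intermediate
12 | 5-methoxy-1,3-bis(methoxymethoxy)-4,6-diprenylbenzene (hydrogen at C2, between the MOM ethers) | COCOc1cc(OCOC)c(CC=C(C)C)c(OC)c1CC=C(C)C | intermediate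
13 | [4-methoxy-2,6-bis(methoxymethoxy)-3,5-diprenylphenyl]lithium (not isolated) | [Li]c1c(OCOC)c(CC=C(C)C)c(OC)c(CC=C(C)C)c1OCOC | intermediate
14 | 2-iodo-5-methoxy-1,3-bis(methoxymethoxy)-4,6-diprenylbenzene | COCOc1c(I)c(OCOC)c(CC=C(C)C)c(OC)c1CC=C(C)C | intermediate
15 | 1-(3-hydroxy-4-methoxyphenyl)ethanone (3'-hydroxy-4'-methoxyacetophenone) | CC(=O)c1ccc(OC)c(O)c1 | starting material
16 | trimethyl({1-[4-methoxy-3-(trimethylsilyloxy)phenyl]ethenyl}oxy)silane (not isolated) | C=C(O[Si](C)(C)C)c1ccc(OC)c(O[Si](C)(C)C)c1 | intermediate
17 | 1-[4-methoxy-3-(trimethylsilyloxy)phenyl]-2-(trimethylsilyloxy)ethanone (not isolated) | C[Si](C)(C)OCC(=O)c1ccc(OC)c(O[Si](C)(C)C)c1 | intermediate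
18 | 2-hydroxy-1-(3-hydroxy-4-methoxyphenyl)ethanone | OCC(=O)c1ccc(OC)c(O)c1 | intermediate
19 | 2-(methoxymethoxy)-1-[4-methoxy-3-(methoxymethoxy)phenyl]ethanone | COCOCC(=O)c1ccc(OC)c(OCOC)c1 | intermediate
20 | carbon monoxide | [C-]#[O+] | starting material
21 | sodium 2-(methoxymethoxy)-1-[4-methoxy-3-(methoxymethoxy)phenyl]ethen-1-olate (enolate geometry undefined, not isolated) | [Na+].[O-]C(=COCOC)c1ccc(OC)c(OCOC)c1 | intermediate
22 | 2-(methoxymethoxy)-1-[4-methoxy-3-(methoxymethoxy)phenyl]-3-[4-methoxy-2,6-bis(methoxymethoxy)-3,5-diprenylphenyl]propane-1,3-dione (racemic at C2) | COCOC(C(=O)c1ccc(OC)c(OCOC)c1)C(=O)c1c(OCOC)c(CC=C(C)C)c(OC)c(CC=C(C)C)c1OCOC | intermediate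
23 | 1-(2,6-dihydroxy-4-methoxy-3,5-diprenylphenyl)-3-(3-hydroxy-4-methoxyphenyl)-2-(methoxymethoxy)propane-1,3-dione (racemic, not isolated) | COCOC(C(=O)c1ccc(OC)c(O)c1)C(=O)c1c(O)c(CC=C(C)C)c(OC)c(CC=C(C)C)c1O | intermediate
24 | 5-hydroxy-2-(3-hydroxy-4-methoxyphenyl)-7-methoxy-3-(methoxymethoxy)-6,8-diprenyl-4H-chromen-4-one (not isolated) | COCOc1c(-c2ccc(OC)c(O)c2)oc2c(CC=C(C)C)c(OC)c(CC=C(C)C)c(O)c2c1=O | intermediate
25 | 3,5-dihydroxy-2-(3-hydroxy-4-methoxyphenyl)-7-methoxy-6,8-diprenyl-4H-chromen-4-one (CNP0261856.0, achiral) | COc1ccc(-c2oc3c(CC=C(C)C)c(OC)c(CC=C(C)C)c(O)c3c(=O)c2O)cc1O | target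

**Step count**

Total: 11 steps. Longest linear sequence: 9 steps (steps 1–7, 10, 11); the ketone arm (steps 8–9) joins at step 10.

**Steps most likely to fail, with fallbacks**

1. Step 10. Slow CO insertion or slow reductive elimination at the crowded aroyl–palladium centre could let proto-deiodination of 14, capture of the aroyl group at the enolate oxygen, or self-condensation of the α-alkoxy enolate take over. The fallback takes C4 from a formyl carbon and forms C3–C4 by an aldol addition instead of catalysis. It sets out from 12, which is lithiated as in step 7 to 13 and quenched with DMF to give 4-methoxy-2,6-bis(methoxymethoxy)-3,5-diprenylbenzaldehyde F1. Ketone 19 is deprotonated with LiN(i-Pr)2 in THF at −78 °C to its lithium enolate F2, and addition of F1 should give the β-hydroxy ketone F3 (aldol addition; the diastereomers are of no consequence). Oxidation with Dess–Martin periodinane and NaHCO3 in CH2Cl2 should then give diketone 22, where the route is rejoined.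

2. Step 11. Protic acid could add a freed ring A phenol to its neighbouring prenyl olefin (chroman formation) in competition with closure of ring C, or the sequence could stall before the pyranone forms. The fallback separates deprotection from ring closure and takes protic acid out of the deprotection. It sets out from 22: Me3SiOTf and 2,2'-bipyridyl in CH2Cl2 at 0 °C, then water (silylative acetal cleavage at near-neutral pH), should give the MOM-free 2-hydroxy-1-(3-hydroxy-4-methoxyphenyl)-3-(2,6-dihydroxy-4-methoxy-3,5-diprenylphenyl)propane-1,3-dione F4, in equilibrium with its cyclic hemiketal. Gentle warming of F4 in AcOH buffered with NaOAc (60 °C), an acid too weak to protonate the prenyl olefins, should close and dehydrate it to 25.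

3. Step 7. Deprotonation at a benzylic-allylic CH2 of a prenyl group (lateral metalation) could compete with ring metalation, or the olefins could take up iodine during the quench. The fallback moves the iodination to a stage where no trisubstituted olefin exists and makes it an electrophilic substitution. It sets out from 6: KOH in aqueous MeOH as in step 5 should give, via 3,5-diallyl-2,6-dihydroxy-4-methoxybenzoic acid F5, the decarboxylated 4,6-diallyl-5-methoxybenzene-1,3-diol F6. NaH and MOMCl in DMF give 4,6-diallyl-5-methoxy-1,3-bis(methoxymethoxy)benzene F7. N-iodosuccinimide in MeCN at 0 °C should then iodinate the one free ring position, which is activated by three oxygens, to give 4,6-diallyl-2-iodo-5-methoxy-1,3-bis(methoxymethoxy)benzene F8; monosubstituted olefins are inert to this reagent without a nucleophile, and no free phenol is present for iodoetherification. Cross-metathesis with 7 and RuCl2(=CHPh)(PCy3)(H2IMes) as in step 4, via 4-allyl-2-iodo-5-methoxy-1,3-bis(methoxymethoxy)-6-prenylbenzene F9, should give 14.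

**Further compounds**

F1 | step 10 | 4-methoxy-2,6-bis(methoxymethoxy)-3,5-diprenylbenzaldehyde | O=Cc1c(OCOC)c(CC=C(C)C)c(OC)c(CC=C(C)C)c1OCOC
F2 | step 10 | lithium 2-(methoxymethoxy)-1-[4-methoxy-3-(methoxymethoxy)phenyl]ethen-1-olate | [Li+].[O-]C(=COCOC)c1ccc(OC)c(OCOC)c1
F3 | step 10 | 3-hydroxy-2-(methoxymethoxy)-1-[4-methoxy-3-(methoxymethoxy)phenyl]-3-[4-methoxy-2,6-bis(methoxymethoxy)-3,5-diprenylphenyl]propan-1-one (racemic diastereomers) | COCOC(C(=O)c1ccc(OC)c(OCOC)c1)C(O)c1c(OCOC)c(CC=C(C)C)c(OC)c(CC=C(C)C)c1OCOC
F4 | step 11 | 2-hydroxy-1-(3-hydroxy-4-methoxyphenyl)-3-(2,6-dihydroxy-4-methoxy-3,5-diprenylphenyl)propane-1,3-dione (racemic) | OC(C(=O)c1ccc(OC)c(O)c1)C(=O)c1c(O)c(CC=C(C)C)c(OC)c(CC=C(C)C)c1O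
F5 | step 7 | 3,5-diallyl-2,6-dihydroxy-4-methoxybenzoic acid | OC(=O)c1c(O)c(CC=C)c(OC)c(CC=C)c1O
F6 | step 7 | 4,6-diallyl-5-methoxybenzene-1,3-diol | COc1c(CC=C)c(O)cc(O)c1CC=C
F7 | step 7 | 4,6-diallyl-5-methoxy-1,3-bis(methoxymethoxy)benzene | COCOc1cc(OCOC)c(CC=C)c(OC)c1CC=C
F8 | step 7 | 4,6-diallyl-2-iodo-5-methoxy-1,3-bis(methoxymethoxy)benzene | COCOc1c(I)c(OCOC)c(CC=C)c(OC)c1CC=C
F9 | step 7 | 4-allyl-2-iodo-5-methoxy-1,3-bis(methoxymethoxy)-6-prenylbenzene | COCOc1c(I)c(OCOC)c(CC=C)c(OC)c1CC=C(C)C
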